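Numbering: tetralin (1,2,3,4-tetrahydronaphthalene) C1 i-Pr, C4 Me, C5/C6 OH, C7 CHO, C8 pyrone. Ring A is the arene, ring B the saturated ring, ring C the pyrone. All bicyclic compounds keep this numbering.
Feature used: in ring B, C4 carries only a one-carbon branch and is bonded to C4a of ring A, the carbon next to the C5 oxygen. The methyl group is therefore treated as a reduced formyl group and C4 as an aldehyde α-carbon, and C4–C4a is cut (radical-cation α-arylation).
Late cuts: the three O-methyl groups (BBr3), C8–C3 of ring C (aryl transfer from lead to the intact styrylpyrone, using the C8 bromine as handle), and C7–CHO (lithiation between OMe and Br).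
Early cuts: acyclic aldehyde 9 comes from a Rh-catalysed asymmetric aryl addition that sets C1, then a two-carbon olefination/hydrogenation and a ring bromination.
Ring order: rings A and C are bought, ring B closes in step 7, and rings A and C are joined in step 16.

Key step: step 7

Assumption: the aryl–pyrone axis is not specified in the target and is not controlled; the antipodes of BINAP and of the imidazolidinone are assigned from the accepted face-selection models of these catalysts.

Step 1
Reactants: 1 3,4-dimethoxyphenylboronic acid; 2 ethyl (E)-4-methylpent-2-enoate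
Product: 3 ethyl (3R)-3-(3,4-dimethoxyphenyl)-4-methylpentanoate
Conditions: Rh(acac)(C2H4)2 (3 mol %), (R)-BINAP (3.3 mol %), 1 (2.5 equiv), dioxane/H2O 10:1, 100 °C
Reagents that add atoms: none
Why: Hayashi–Miyaura reaction, in which the aryl–rhodium species inserts the E-enoate through the alkene face left open by (R)-BINAP, so the aryl group should arrive at C3 in the R sense (future C1) before hydrolysis releases the ester.

Step 2
Reactants: 3 ethyl (3R)-3-(3,4-dimethoxyphenyl)-4-methylpentanoate
Product: 4 (3R)-3-(3,4-dimethoxyphenyl)-4-methylpentanal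
Conditions: i-Bu2AlH (1.1 equiv), toluene, −78 °C; MeOH, then aq potassium sodium tartrate
Reagents that add atoms: none
Why: Partial ester reduction, in which the aluminium hemiacetal persists at −78 °C and collapses to the aldehyde only on work-up, leaving the β-stereocentre untouched.

Step 3
Reactants: 4 (3R)-3-(3,4-dimethoxyphenyl)-4-methylpentanal; 5 triethyl phosphonoacetate
Product: 6 ethyl (2E,5R)-5-(3,4-dimethoxyphenyl)-6-methylhept-2-enoate
Conditions: LiCl, DBU, MeCN, 0 °C to rt
Reagents that add atoms: none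
Why: Horner–Wadsworth–Emmons olefination under Masamune–Roush conditions, which adds the two carbons that become C4 and its one-carbon branch and should give the E-enoate under mild base.

Step 4
Reactants: 6 ethyl (2E,5R)-5-(3,4-dimethoxyphenyl)-6-methylhept-2-enoate
Product: 7 ethyl (5R)-5-(3,4-dimethoxyphenyl)-6-methylheptanoate
Conditions: H2 (1 atm), Pd/C (10 wt %), EtOAc, rt
Reagents that add atoms: none
Why: Catalytic hydrogenation of the conjugated alkene, placed before the bromination so that no C–Br bond is exposed to Pd/H2.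

Step 5
Reactants: 7 ethyl (5R)-5-(3,4-dimethoxyphenyl)-6-methylheptanoate
Product: 8 ethyl (5R)-5-(2-bromo-4,5-dimethoxyphenyl)-6-methylheptanoate
Conditions: NBS (1.05 equiv), MeCN, 0 °C, dark
Reagents that add atoms: N-bromosuccinimide O=C1CCC(=O)N1Br
Why: Electrophilic aromatic bromination, which in 4-alkylveratroles goes to the position para to the meta-methoxy group and ortho to the chain (future C8), while polar dark conditions suppress benzylic radical bromination.

Step 6
Reactants: 8 ethyl (5R)-5-(2-bromo-4,5-dimethoxyphenyl)-6-methylheptanoate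
Product: 9 (5R)-5-(2-bromo-4,5-dimethoxyphenyl)-6-methylheptanal
Conditions: i-Bu2AlH (1.1 equiv), toluene, −78 °C; MeOH, then aq potassium sodium tartrate
Reagents that add atoms: none
Why: Partial ester reduction as in step 2, with the aryl bromide inert to i-Bu2AlH at −78 °C.

Step 7
Reactants: 9 (5R)-5-(2-bromo-4,5-dimethoxyphenyl)-6-methylheptanal
Product: 10 (1R,4S)-8-bromo-1-isopropyl-5,6-dimethoxytetralin-4-carbaldehyde (trans)
Conditions: (2R,5R)-5-benzyl-2-tert-butyl-3-methylimidazolidin-4-one·CF3CO2H (20 mol %), (NH4)2Ce(NO3)6 (2.2 equiv), H2O (2 equiv), DME, −30 °C; cold aq NaHCO3, crude product used at once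
Reagents that add atoms: none
Why: Condensation of 9 with the secondary amine gives the E-enamine, the most easily oxidised species in the flask; tetravalent cerium removes one electron to leave a delocalised N–C–C radical cation whose electrophilic α-carbon bonds to C4a, and a second electron transfer, deprotonation at C4a and iminium hydrolysis then deliver 10 and free catalyst. The closest known reaction type is the enantioselective intramolecular α-arylation of aldehydes by SOMO organocatalysis, established for ω-(alkoxyaryl) aldehydes that close to tetralin carbaldehydes. Ring B closes as a six-membered ring by attack on the ortho carbon (6-endo counted through the C8a–C4a arene bond, 6-exo with respect to C4a=C5), which should be preferred to 5-exo ipso attack at the fully substituted C8a. The new C4 centre is set by the catalyst: in the (2R,5R) series the benzyl and tert-butyl groups cover the Si face of the enamine α-carbon, so C4a bonds to the Re face and gives 4S, and this pairing is matched because the peri contacts C8-Br/C1 and C5-OMe/C4 push both substituents pseudo-axial, which only the trans isomer allows. The step needs ortho regioselectivity, and the substrate secures it, since C8 is blocked by bromine and attack at C4a places spin density on C5, where the methoxy oxygen stabilises the cyclohexadienyl radical and the derived cation. Epimerisation of the α-aryl aldehyde is limited by the low temperature, the cold bicarbonate work-up and immediate reduction in step 8.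

Step 8
Reactants: 10 (1R,4S)-8-bromo-1-isopropyl-5,6-dimethoxytetralin-4-carbaldehyde
Product: 11 [(1R,4S)-8-bromo-1-isopropyl-5,6-dimethoxytetralin-4-yl]methanol
Conditions: NaBH4, MeOH/CH2Cl2, 0 °C
Reagents that add atoms: none
Why: Borohydride reduction of the aldehyde removes the acidity of the C4 hydrogen and so fixes the C4 configuration.

Step 9
Reactants: 11 [(1R,4S)-8-bromo-1-isopropyl-5,6-dimethoxytetralin-4-yl]methanol
Product: 12 [(1R,4S)-8-bromo-1-isopropyl-5,6-dimethoxytetralin-4-yl]methyl methanesulfonate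
Conditions: MsCl, Et3N, CH2Cl2, 0 °C; used without storage
Reagents that add atoms: methanesulfonyl chloride CS(=O)(=O)Cl
Why: Sulfonylation of a primary alcohol at oxygen, which does not involve C4.

Step 10
Reactants: 12 [(1R,4S)-8-bromo-1-isopropyl-5,6-dimethoxytetralin-4-yl]methyl methanesulfonate
Product: 13 (1R,4S)-8-bromo-1-isopropyl-5,6-dimethoxy-4-methyltetralin
Conditions: LiEt3BH (3 equiv), THF, 0 °C to rt; H2O
Reagents that add atoms: none
Why: SN2 hydride displacement of a primary sulfonate by the strongly nucleophilic triethylborohydride turns the branch into the methyl group, with the aryl bromide and aryl ethers inert at this temperature.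

Step 11
Reactants: 13 (1R,4S)-8-bromo-1-isopropyl-5,6-dimethoxy-4-methyltetralin
Product: 15 (1R,4S)-8-bromo-1-isopropyl-5,6-dimethoxy-4-methyltetralin-7-carbaldehyde, via C7-lithiated bromoarene 14 (not isolated)
Conditions: LiN(i-Pr)2 (1.3 equiv), THF, −78 °C; DMF, −78 to 0 °C; aq NH4Cl
Reagents that add atoms: N,N-dimethylformamide CN(C)C=O
Why: Directed ortho-metalation and formylation, since C7–H is the only arene hydrogen and is acidified by the flanking OMe and Br, the amide base does not exchange bromine, and at −78 °C the ortho-bromoaryllithium should last long enough to be trapped.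

Step 12
Reactants: 15 (1R,4S)-8-bromo-1-isopropyl-5,6-dimethoxy-4-methyltetralin-7-carbaldehyde
Product: 16 2-[(1R,4S)-8-bromo-1-isopropyl-5,6-dimethoxy-4-methyltetralin-7-yl]-1,3-dioxolane
Conditions: HOCH2CH2OH (5 equiv), TsOH·H2O (5 mol %), toluene, reflux, azeotropic removal of water
Reagents that add atoms: ethylene glycol OCCO
Why: Acid-catalysed acetalisation, known for 2,6-disubstituted benzaldehydes, masks the formyl group against n-BuLi in step 13.

Step 13
Reactants: 16 2-[(1R,4S)-8-bromo-1-isopropyl-5,6-dimethoxy-4-methyltetralin-7-yl]-1,3-dioxolane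
Product: 18 [(1R,4S)-7-(1,3-dioxolan-2-yl)-1-isopropyl-5,6-dimethoxy-4-methyltetralin-8-yl]boronic acid, via C8 aryllithium 17 (not isolated)
Conditions: n-BuLi (1.1 equiv), THF, −78 °C; B(OMe)3 (3 equiv), −78 °C to rt; aq NH4Cl
Reagents that add atoms: trimethyl borate COB(OC)OC; water O
Why: Bromine–lithium exchange followed by borylation, in which exchange is fast even at the flanked C8 and is helped by chelation to an acetal oxygen, the electrophile is small, and the near-neutral hydrolysis spares the dioxolane.

Step 14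
Reactants: 19 4-hydroxy-6-methyl-2H-pyran-2-one; 20 4-methoxybenzaldehyde
Product: 22 4-hydroxy-6-[2-hydroxy-2-(4-methoxyphenyl)ethyl]-2H-pyran-2-one (racemic), via dilithio pyrone dianion 21 (not isolated)
Conditions: LiN(i-Pr)2 (2.3 equiv), THF, −78 to −20 °C; 20, −78 °C; aq HCl
Reagents that add atoms: none
Why: Dianion aldol addition, in which the second deprotonation takes place at the C6 methyl group and this vinylogous carbanion is the most nucleophilic site, so the aldehyde should add there and not at C3.

Step 15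
Reactants: 22 4-hydroxy-6-[2-hydroxy-2-(4-methoxyphenyl)ethyl]-2H-pyran-2-one
Product: 23 4-hydroxy-6-[(E)-2-(4-methoxyphenyl)ethenyl]-2H-pyran-2-one
Conditions: TsOH·H2O (20 mol %), 1,4-dioxane, 90 °C
Reagents that add atoms: none
Why: Acid-catalysed E1 dehydration through the 4-methoxybenzyl cation gives the fully conjugated alkene, for which the E isomer is strongly favoured.

Step 16
Reactants: 18 [(1R,4S)-7-(1,3-dioxolan-2-yl)-1-isopropyl-5,6-dimethoxy-4-methyltetralin-8-yl]boronic acid; 23 4-hydroxy-6-[(E)-2-(4-methoxyphenyl)ethenyl]-2H-pyran-2-one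
Product: 25 3-[(1R,4S)-7-(1,3-dioxolan-2-yl)-1-isopropyl-5,6-dimethoxy-4-methyltetralin-8-yl]-4-hydroxy-6-[(E)-2-(4-methoxyphenyl)ethenyl]-2H-pyran-2-one, via aryllead triacetate 24 (not isolated)
Conditions: 18 (1.1 equiv), Pb(OAc)4 (1.0 equiv), Hg(OAc)2 (10 mol %), CHCl3, 40 °C; then 23 (0.9 equiv), pyridine (4 equiv), CHCl3, 60 °C
Reagents that add atoms: none
Why: Pinhey arylation, in which boron-to-lead exchange gives the aryllead triacetate, the pyrone enolate replaces an acetate on tetravalent lead and reductive ligand coupling joins pyrone C3 to C8; this reaction type is known for 4-hydroxycoumarins and cyclic 1,3-dicarbonyl compounds and tolerates two ortho substituents on the aryl group.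

Step 17
Reactants: 25 3-[(1R,4S)-7-(1,3-dioxolan-2-yl)-1-isopropyl-5,6-dimethoxy-4-methyltetralin-8-yl]-4-hydroxy-6-[(E)-2-(4-methoxyphenyl)ethenyl]-2H-pyran-2-one
Product: 26 (1R,4S)-8-{4-hydroxy-6-[(E)-2-(4-methoxyphenyl)ethenyl]-2-oxo-2H-pyran-3-yl}-1-isopropyl-5,6-dimethoxy-4-methyltetralin-7-carbaldehyde
Conditions: 1 M aq HCl, THF, rt
Reagents that add atoms: water O
Why: Acetal hydrolysis through an oxocarbenium ion stabilised by the ortho-methoxy group, under conditions that leave the pyrone and the alkene intact, any ring-chain tautomer with the pyrone 4-OH being of no consequence.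

Step 18
Reactants: 26 (1R,4S)-8-{4-hydroxy-6-[(E)-2-(4-methoxyphenyl)ethenyl]-2-oxo-2H-pyran-3-yl}-1-isopropyl-5,6-dimethoxy-4-methyltetralin-7-carbaldehyde
Product: 27 heimiomycin A
Conditions: BBr3 (10 equiv), CH2Cl2, −78 °C to rt; H2O
Reagents that add atoms: none
Why: Lewis-acid cleavage of the three aryl methyl ethers (boron-complexed oxonium, then SN2 attack of bromide on methyl), a standard operation on alkoxybenzaldehydes that touches neither stereocentre nor the E-alkene.

Compound list
1 | 3,4-dimethoxyphenylboronic acid | COc1ccc(B(O)O)cc1OC | starting material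
2 | ethyl (E)-4-methylpent-2-enoate | CCOC(=O)/C=C/C(C)C | starting material
3 | ethyl (3R)-3-(3,4-dimethoxyphenyl)-4-methylpentanoate | CC(C)[C@H](c1ccc(OC)c(OC)c1)CC(=O)OCC | intermediate
4 | (3R)-3-(3,4-dimethoxyphenyl)-4-methylpentanal | CC(C)[C@H](c1ccc(OC)c(OC)c1)CC=O | intermediate
5 | triethyl phosphonoacetate | CCOC(=O)CP(=O)(OCC)OCC | starting material
6 | ethyl (2E,5R)-5-(3,4-dimethoxyphenyl)-6-methylhept-2-enoate | CC(C)[C@H](c1ccc(OC)c(OC)c1)C/C=C/C(=O)OCC | intermediate
7 | ethyl (5R)-5-(3,4-dimethoxyphenyl)-6-methylheptanoate | CC(C)[C@H](c1ccc(OC)c(OC)c1)CCCC(=O)OCC | intermediate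
8 | ethyl (5R)-5-(2-bromo-4,5-dimethoxyphenyl)-6-methylheptanoate | CC(C)[C@H](c1c(Br)cc(OC)c(OC)c1)CCCC(=O)OCC | intermediate
9 | (5R)-5-(2-bromo-4,5-dimethoxyphenyl)-6-methylheptanal | CC(C)[C@H](c1c(Br)cc(OC)c(OC)c1)CCCC=O | intermediate
10 | (1R,4S)-8-bromo-1-isopropyl-5,6-dimethoxytetralin-4-carbaldehyde | CC(C)[C@H]1CC[C@H](C=O)c2c(OC)c(OC)cc(Br)c21 | intermediate
11 | [(1R,4S)-8-bromo-1-isopropyl-5,6-dimethoxytetralin-4-yl]methanol | CC(C)[C@H]1CC[C@H](CO)c2c(OC)c(OC)cc(Br)c21 | intermediate
12 | [(1R,4S)-8-bromo-1-isopropyl-5,6-dimethoxytetralin-4-yl]methyl methanesulfonate | CC(C)[C@H]1CC[C@H](COS(C)(=O)=O)c2c(OC)c(OC)cc(Br)c21 | intermediate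
13 | (1R,4S)-8-bromo-1-isopropyl-5,6-dimethoxy-4-methyltetralin | CC(C)[C@H]1CC[C@H](C)c2c(OC)c(OC)cc(Br)c21 | intermediate
14 | (1R,4S)-8-bromo-7-lithio-1-isopropyl-5,6-dimethoxy-4-methyltetralin | CC(C)[C@H]1CC[C@H](C)c2c(OC)c(OC)c([Li])c(Br)c21 | intermediate
15 | (1R,4S)-8-bromo-1-isopropyl-5,6-dimethoxy-4-methyltetralin-7-carbaldehyde | CC(C)[C@H]1CC[C@H](C)c2c(OC)c(OC)c(C=O)c(Br)c21 | intermediate
16 | 2-[(1R,4S)-8-bromo-1-isopropyl-5,6-dimethoxy-4-methyltetralin-7-yl]-1,3-dioxolane | CC(C)[C@H]1CC[C@H](C)c2c(OC)c(OC)c(C3OCCO3)c(Br)c21 | intermediate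
17 | 2-[(1R,4S)-8-lithio-1-isopropyl-5,6-dimethoxy-4-methyltetralin-7-yl]-1,3-dioxolane | CC(C)[C@H]1CC[C@H](C)c2c(OC)c(OC)c(C3OCCO3)c([Li])c21 | intermediate
18 | [(1R,4S)-7-(1,3-dioxolan-2-yl)-1-isopropyl-5,6-dimethoxy-4-methyltetralin-8-yl]boronic acid | CC(C)[C@H]1CC[C@H](C)c2c(OC)c(OC)c(C3OCCO3)c(B(O)O)c21 | intermediate
19 | 4-hydroxy-6-methyl-2H-pyran-2-one | Cc1cc(O)cc(=O)o1 | starting material
20 | 4-methoxybenzaldehyde | COc1ccc(C=O)cc1 | starting material
21 | dilithio dianion of 19 (4-oxide, 6-CH2Li) | [Li]Cc1cc(O[Li])cc(=O)o1 | intermediate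
22 | 4-hydroxy-6-[2-hydroxy-2-(4-methoxyphenyl)ethyl]-2H-pyran-2-one (racemic) | COc1ccc(C(O)Cc2cc(O)cc(=O)o2)cc1 | intermediate
23 | 4-hydroxy-6-[(E)-2-(4-methoxyphenyl)ethenyl]-2H-pyran-2-one | COc1ccc(/C=C/c2cc(O)cc(=O)o2)cc1 | intermediate
24 | [(1R,4S)-7-(1,3-dioxolan-2-yl)-1-isopropyl-5,6-dimethoxy-4-methyltetralin-8-yl]lead triacetate | CC(C)[C@H]1CC[C@H](C)c2c(OC)c(OC)c(C3OCCO3)c([Pb](OC(C)=O)(OC(C)=O)OC(C)=O)c21 | intermediate
25 | 3-[(1R,4S)-7-(1,3-dioxolan-2-yl)-1-isopropyl-5,6-dimethoxy-4-methyltetralin-8-yl]-4-hydroxy-6-[(E)-2-(4-methoxyphenyl)ethenyl]-2H-pyran-2-one | CC(C)[C@H]1CC[C@H](C)c2c(OC)c(OC)c(C3OCCO3)c(-c3c(O)cc(/C=C/c4ccc(OC)cc4)oc3=O)c21 | intermediate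
26 | (1R,4S)-8-{4-hydroxy-6-[(E)-2-(4-methoxyphenyl)ethenyl]-2-oxo-2H-pyran-3-yl}-1-isopropyl-5,6-dimethoxy-4-methyltetralin-7-carbaldehyde | CC(C)[C@H]1CC[C@H](C)c2c(OC)c(OC)c(C=O)c(-c3c(O)cc(/C=C/c4ccc(OC)cc4)oc3=O)c21 | intermediate
27 | heimiomycin A | CC(C)[C@H]1CC[C@H](C)c2c(O)c(O)c(C=O)c(-c3c(O)cc(/C=C/c4ccc(O)cc4)oc3=O)c21 | target

Total step count: 18. Longest linear sequence: 16 (steps 1–13 and 16–18); steps 14 and 15 form the two-step pyrone branch.

Steps most likely to fail

Step 7. Electron transfer from the dimethoxyarene to tetravalent cerium (ring oxidation or nitration) may compete with enamine oxidation. Closure onto the bromine-deactivated, doubly flanked C4a may be slow. Facial selectivity may erode, and C4 may epimerise during work-up. The fallback forms the same C4–C4a bond by a closed-shell, stereospecific Friedel–Crafts reaction; it sets out from 9 and returns at 11. Enamine-catalysed α-chlorination of 9 with (5R)-5-benzyl-2,2,3-trimethylimidazolidin-4-one·CF3CO2H and 2,3,4,5,6,6-hexachlorocyclohexa-2,4-dien-1-one in acetone at −30 °C should give (2R,5R)-5-(2-bromo-4,5-dimethoxyphenyl)-2-chloro-6-methylheptanal F1. Reduction with NaBH4 in the same flask should give (2R,5R)-5-(2-bromo-4,5-dimethoxyphenyl)-2-chloro-6-methylheptan-1-ol F2. KOH in aqueous EtOH should close this with inversion to (2S)-2-[(3R)-3-(2-bromo-4,5-dimethoxyphenyl)-4-methylpentyl]oxirane F3. Intramolecular epoxide–arene cyclisation (SnCl4, CH2Cl2, −78 °C) should open the internal epoxide carbon by attack of C4a with a second inversion, in a 6-exo mode, and deliver 11 directly.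

Step 16. Boron-to-lead exchange at the doubly flanked C8 may be sluggish. Protodemetalation may take over, unconsumed lead tetraacetate may acetoxylate the pyrone enol, and ligand coupling may be slow for steric reasons. The fallback no longer transfers an intact pyrone but builds ring C on a small C8 side chain; it sets out from 16 and returns at 25. Pd-catalysed coupling of 16 with commercial (2-ethoxy-2-oxoethyl)zinc bromide (Pd(dba)2, P(t-Bu)3, THF, rt to 60 °C) should give ethyl 2-[(1R,4S)-7-(1,3-dioxolan-2-yl)-1-isopropyl-5,6-dimethoxy-4-methyltetralin-8-yl]acetate F4. This arylation of a Reformatsky reagent is known for 2,6-disubstituted aryl bromides. Claisen-type C-acetylation (LiN(SiMe3)2, 2 equiv, then 1-acetylimidazole) should give ethyl 2-[(1R,4S)-7-(1,3-dioxolan-2-yl)-1-isopropyl-5,6-dimethoxy-4-methyltetralin-8-yl]-3-oxobutanoate F5. Its dianion (NaH, then n-BuLi) is acylated at the terminal carbon with methyl (E)-4-methoxycinnamate to give ethyl (E)-2-[(1R,4S)-7-(1,3-dioxolan-2-yl)-1-isopropyl-5,6-dimethoxy-4-methyltetralin-8-yl]-7-(4-methoxyphenyl)-3,5-dioxohept-6-enoate F6. Enol lactonisation with DBU in refluxing toluene should then close the 4-hydroxy-2-pyrone 25.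

Step 11. The ortho-bromoaryllithium may lose LiBr (aryne formation), bromine may be transferred between arenes, or deprotonation may be incomplete next to the twisted methoxy groups. The fallback replaces deprotonation by electrophilic substitution; it sets out from 13 and returns at 15. Rieche formylation (Cl2CHOMe, TiCl4, CH2Cl2, −78 to 0 °C) can attack only C7, the single free arene position, which lies ortho to the C6 methoxy group that binds titanium. No compound outside the list is made on this path (F0).

Further compounds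
F1 | step 7 | (2R,5R)-5-(2-bromo-4,5-dimethoxyphenyl)-2-chloro-6-methylheptanal | CC(C)[C@H](c1c(Br)cc(OC)c(OC)c1)CC[C@H](C=O)Cl
F2 | step 7 | (2R,5R)-5-(2-bromo-4,5-dimethoxyphenyl)-2-chloro-6-methylheptan-1-ol | CC(C)[C@H](c1c(Br)cc(OC)c(OC)c1)CC[C@H](CO)Cl
F3 | step 7 | (2S)-2-[(3R)-3-(2-bromo-4,5-dimethoxyphenyl)-4-methylpentyl]oxirane | CC(C)[C@H](c1c(Br)cc(OC)c(OC)c1)CC[C@H]1CO1
F4 | step 16 | ethyl 2-[(1R,4S)-7-(1,3-dioxolan-2-yl)-1-isopropyl-5,6-dimethoxy-4-methyltetralin-8-yl]acetate | CC(C)[C@H]1CC[C@H](C)c2c(OC)c(OC)c(C3OCCO3)c(CC(=O)OCC)c21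
F5 | step 16 | ethyl 2-[(1R,4S)-7-(1,3-dioxolan-2-yl)-1-isopropyl-5,6-dimethoxy-4-methyltetralin-8-yl]-3-oxobutanoate (α-centre not defined) | CC(C)[C@H]1CC[C@H](C)c2c(OC)c(OC)c(C3OCCO3)c(C(C(C)=O)C(=O)OCC)c21
F6 | step 16 | ethyl (E)-2-[(1R,4S)-7-(1,3-dioxolan-2-yl)-1-isopropyl-5,6-dimethoxy-4-methyltetralin-8-yl]-7-(4-methoxyphenyl)-3,5-dioxohept-6-enoate (α-centre not defined) | CC(C)[C@H]1CC[C@H](C)c2c(OC)c(OC)c(C3OCCO3)c(C(C(=O)OCC)C(=O)CC(=O)/C=C/c3ccc(OC)cc3)c21
F0 | step 11 | none | none
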